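**Plan**
Numbering: the 6-hydroxychromone half is unprimed (its benzo ring is ring A: C4a, C5, C6, C7, C8, C8a) and the 8-hydroxychromone half is primed. Both phenols travel as methyl ethers, so the last cuts are two O–CH3 bonds.
Cuts: the unprimed pyranone is opened at O1–C2 and C2–C3, back to a 2-hydroxy-5-methoxy-6-arylacetophenone. Ring A is then taken back by two hydrogens to a 2-acetyl-3-aryl-4-methoxycyclohex-2-enone, and C5–C5' and C4a–C8a are cut together.
Enabling feature: in that cyclohexenone, C4a and C5 are the two carbons of an ynone triple bond (C4 is the ketone), and C8a is the carbonyl carbon of an ester tied to C5 through C6, C7 and C8. One arylmetal addition followed by acyl substitution therefore builds the biaryl bond and ring A at once.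
Forward order: primed pyranone ring, then C5' bromination and borylation; acyclic ynone ester from an acetal, a silylacetylene and acetyl chloride; ring A as a cyclohexenone in the union step; aromatisation; unprimed pyranone ring; demethylation.
Stereochemistry: the target has no stereocentre. The only sp3 centre of the route (C6, methoxy-bearing) is racemic and is erased on aromatisation.

Key step: step 8

Assumption: the target structure carries no descriptor for the C5–C5' axis, so the biaryl is made without control of axial configuration.

**Step 1**
Reactants: 1 methyl 4,4-dimethoxybutanoate; 2 bis(trimethylsilyl)acetylene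
Product: 3 methyl 4-methoxy-6-(trimethylsilyl)hex-5-ynoate (racemic)
Conditions: 2 (1.5 equiv), TiCl4 (1.1 equiv), CH2Cl2, −78 °C; then H2O
Reagents that add atoms: none
Why: Lewis-acid-promoted alkynylation of an acetal with an alkynylsilane (the alkyne counterpart of the Hosomi–Sakurai reaction): TiCl4 ionises one methoxy group, the oxocarbenium ion is captured by 2 with loss of one silyl group, and the propargylic methyl ether arises directly, so that no free γ-hydroxy ester prone to lactonisation is ever present; the new stereocentre forms without control (racemic) and is erased in step 9.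

**Step 2**
Reactants: 3 methyl 4-methoxy-6-(trimethylsilyl)hex-5-ynoate
Product: 4 methyl 4-methoxyhex-5-ynoate (racemic)
Conditions: K2CO3 (0.2 equiv), MeOH, 0 °C to rt
Reagents that add atoms: none
Why: Methoxide-catalysed protodesilylation of an alkynylsilane, run in methanol so that any transesterification of the methyl ester is degenerate.

**Step 3**
Reactants: 4 methyl 4-methoxyhex-5-ynoate; 5 acetyl chloride
Product: 6 methyl 4-methoxy-7-oxooct-5-ynoate (racemic)
Conditions: PdCl2(PPh3)2 (2 mol %), CuI (4 mol %), Et3N (1.2 equiv), THF, rt
Reagents that add atoms: none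
Why: Acyl Sonogashira coupling, in which zerovalent palladium inserts into the acyl chloride, the copper acetylide transmetallates and reductive elimination gives the ynone at room temperature without a strong base, so the ester and the propargylic ether are left alone and the small excess of amine limits ketene formation.

**Step 4**
Reactants: 7 2'-hydroxy-3'-methoxyacetophenone; 8 ethyl 3-phenylpropanoate
Product: 10 8-methoxy-2-(2-phenylethyl)chromen-4-one, via 1,3-diketone 9 (not isolated)
Conditions: NaH (4 equiv), THF, reflux; then conc. HCl, MeOH, reflux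
Reagents that add atoms: none
Why: Crossed Claisen condensation of the acetophenone enolate with the ester gives the β-diketone, whose acid-catalysed cyclodehydration (phenol oxygen onto the distal carbonyl, loss of water) closes the primed pyranone ring, the standard entry to 2-(2-phenylethyl)chromones.

**Step 5**
Reactants: 10 8-methoxy-2-(2-phenylethyl)chromen-4-one
Product: 11 5-bromo-8-methoxy-2-(2-phenylethyl)chromen-4-one
Conditions: NBS (1.1 equiv), [Cp*Rh(MeCN)3](SbF6)2 (5 mol %), PivOH (1.1 equiv), ClCH2CH2Cl, 60 °C, dark
Reagents that add atoms: N-bromosuccinimide, O=C1CCC(=O)N1Br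
Why: Carbonyl-directed C–H bromination with a cationic trivalent rhodium catalyst, a reaction type known for chromones: the C4' oxygen steers cyclometallation to the peri C5'–H, which is also para to the 8'-methoxy group, so direction and ring electronics agree and attack at C3' or C7' is held back.

**Step 6**
Reactants: 11 5-bromo-8-methoxy-2-(2-phenylethyl)chromen-4-one
Product: 12 8-methoxy-2-(2-phenylethyl)-5-(4,4,5,5-tetramethyl-1,3,2-dioxaborolan-2-yl)chromen-4-one
Conditions: B2pin2 (1.5 equiv), PdCl2(dppf) (5 mol %), KOAc (3 equiv), 1,4-dioxane, 90 °C
Reagents that add atoms: bis(pinacolato)diboron, CC1(C)OB(OC1(C)C)B1OC(C)(C)C(C)(C)O1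
Why: Miyaura borylation, which tolerates ortho-acyl aryl bromides and uses the weak base acetate, so neither the pyranone ring nor the acidic 2'-CH2 group is disturbed.

**Step 7**
Reactants: 12 the pinacol boronate
Product: 13 [8-methoxy-4-oxo-2-(2-phenylethyl)chromen-5-yl]boronic acid
Conditions: NaIO4 (3 equiv), NH4OAc (3 equiv), acetone/H2O, rt
Reagents that add atoms: water, O
Why: Oxidative deprotection of a pinacol boronate, in which periodate cleaves the pinacol released by the hydrolysis equilibrium and so drives it to the free boronic acid, the form that transmetallates readily to nickel.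

**Step 8**
Reactants: 6 methyl 4-methoxy-7-oxooct-5-ynoate; 13 [8-methoxy-4-oxo-2-(2-phenylethyl)chromen-5-yl]boronic acid
Product: 14 5-(2-acetyl-6-methoxy-3-oxocyclohex-1-en-1-yl)-8-methoxy-2-(2-phenylethyl)chromen-4-one (racemic)
Conditions: Ni(OAc)2·4H2O (10 mol %), 2-[2-(diphenylphosphanyl)phenyl]-4,4-dimethyl-4,5-dihydro-1,3-oxazole (10 mol %), 13 (1.5 equiv), MeCN/2-MeTHF, 80 °C
Reagents that add atoms: none
Why: Proposed new method: Transmetallation of 13 to the divalent nickel acetate (later methoxide) complex gives an arylnickel species that adds syn across the triple bond of 6, aryl to the carbon β to the ketone (C5–C5') and nickel to the α-carbon (C4a), and the E-alkenylnickel then inverts through its nickel allenolate form to the Z isomer, with nickel cis to the ester-bearing chain. The Z-alkenylnickel attacks the ester carbonyl in a 6-exo-trig closure (C4a–C8a) and the tetrahedral intermediate expels methoxide; the nickel methoxide takes up the next boronic acid, so turnover needs no proton and an aprotic medium can be chosen to hold back protodemetallation. The closest known reaction type is the anti-carbometallative arylative cyclisation of aryl-substituted alkynes onto tethered ketones, enones and esters with Ni(OAc)2 and P,N ligands, five- and six-membered rings included; new here are the acyl substituent on the alkyne and the peri-carbonyl boronic acid. No stereocentre is created, since the methoxy-bearing carbon is carried through racemic from 6 and any diastereomerism with the hindered aryl–cyclohexenyl axis disappears in step 9. The step needs β-selective aryl delivery and E-to-Z isomerisation, and both follow from the polarisation of the ynone, which places nickel on the enolisable α-carbon. Making the inter-ring bond at a linear sp carbon avoids the congestion of joining two peri-substituted arenes directly.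

**Step 9**
Reactants: 14 the cyclohexenone
Product: 15 5-(2-acetyl-3-hydroxy-6-methoxyphenyl)-8-methoxy-2-(2-phenylethyl)chromen-4-one
Conditions: Pd(O2CCF3)2 (5 mol %), 2-(dimethylamino)pyridine (10 mol %), TsOH·H2O (20 mol %), O2 (1 atm), DMSO, 80 °C
Reagents that add atoms: none
Why: Aerobic palladium-catalysed dehydrogenation of a cyclohexenone to a phenol: a divalent palladium enolate forms at the ring methylene next to the ketone (C8), β-hydride elimination from C7 gives the 4-methoxycyclohexa-2,5-dienone, and this tautomerises to the 4-methoxyphenol pattern of ring A, whereas the acetyl enolate has no β-hydrogen and cannot react on; the racemic stereocentre disappears here.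

**Step 10**
Reactants: 15 the phenol; 16 3-phenylpropanoyl chloride
Product: 17 2-acetyl-4-methoxy-3-[8-methoxy-4-oxo-2-(2-phenylethyl)chromen-5-yl]phenyl 3-phenylpropanoate
Conditions: Et3N (1.5 equiv), DMAP (cat.), CH2Cl2, 0 °C to rt
Reagents that add atoms: none
Why: DMAP-catalysed O-acylation of the only free hydroxyl group, which makes the following C-acylation intramolecular, so that no strong base meets an external acylating agent while the acidic 2'-CH2 of the finished chromone is present.

**Step 11**
Reactants: 17 the aryl ester
Product: 19 6,8'-dimethoxy-2,2'-bis(2-phenylethyl)-[5,5'-bichromene]-4,4'-dione, via 1,3-diketone 18 (not isolated)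
Conditions: KOt-Bu (2.5 equiv), THF, 0 °C to rt; then conc. HCl, MeOH, reflux
Reagents that add atoms: none
Why: Baker–Venkataraman rearrangement (the acetyl enolate attacks the neighbouring aryl ester through a six-membered transition state, forming C2–C3) followed by acid-catalysed cyclodehydration (O1–C2) closes the unprimed pyranone ring, while deprotonation or alkoxide addition at the primed chromone is reversible, has no productive outlet and is undone on acidification.

**Step 12**
Reactants: 19 the dimethyl ether
Product: 20 6,8'-dihydroxy-2,2'-bis(2-phenylethyl)-[5,5'-bichromene]-4,4'-dione (CNP0392394.0)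
Conditions: BBr3 (6 equiv), CH2Cl2, −78 °C to rt; then H2O
Reagents that add atoms: none
Why: Lewis-acid cleavage of aryl methyl ethers, in which BBr3 binds each ether oxygen and bromide removes the methyl group by SN2, the excess covering the two chromone carbonyls that also bind boron, and hydrolysis of the aryl borates frees both phenols without harm to the pyranone rings or the phenethyl chains.

**Compound list**
1 | methyl 4,4-dimethoxybutanoate | COC(=O)CCC(OC)OC | starting material
2 | bis(trimethylsilyl)acetylene | C[Si](C)(C)C#C[Si](C)(C)C | starting material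
3 | methyl 4-methoxy-6-(trimethylsilyl)hex-5-ynoate (racemic) | COC(=O)CCC(OC)C#C[Si](C)(C)C | intermediate
4 | methyl 4-methoxyhex-5-ynoate (racemic) | COC(=O)CCC(OC)C#C | intermediate
5 | acetyl chloride | CC(=O)Cl | starting material
6 | methyl 4-methoxy-7-oxooct-5-ynoate (racemic) | CC(=O)C#CC(OC)CCC(=O)OC | intermediate
7 | 2'-hydroxy-3'-methoxyacetophenone | CC(=O)c1cccc(OC)c1O | starting material
8 | ethyl 3-phenylpropanoate | CCOC(=O)CCc1ccccc1 | starting material
9 | 1-(2-hydroxy-3-methoxyphenyl)-5-phenylpentane-1,3-dione | COc1cccc(C(=O)CC(=O)CCc2ccccc2)c1O | intermediate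
10 | 8-methoxy-2-(2-phenylethyl)chromen-4-one | COc1cccc2c1oc(CCc1ccccc1)cc2=O | intermediate
11 | 5-bromo-8-methoxy-2-(2-phenylethyl)chromen-4-one | COc1ccc(Br)c2c1oc(CCc1ccccc1)cc2=O | intermediate
12 | 8-methoxy-2-(2-phenylethyl)-5-(4,4,5,5-tetramethyl-1,3,2-dioxaborolan-2-yl)chromen-4-one | COc1ccc(B3OC(C)(C)C(C)(C)O3)c2c1oc(CCc1ccccc1)cc2=O | intermediate
13 | [8-methoxy-4-oxo-2-(2-phenylethyl)chromen-5-yl]boronic acid | OB(O)c1ccc(OC)c2oc(CCc3ccccc3)cc(=O)c12 | intermediate
14 | 5-(2-acetyl-6-methoxy-3-oxocyclohex-1-en-1-yl)-8-methoxy-2-(2-phenylethyl)chromen-4-one (racemic) | CC(=O)C1=C(c2ccc(OC)c3oc(CCc4ccccc4)cc(=O)c23)C(OC)CCC1=O | intermediate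
15 | 5-(2-acetyl-3-hydroxy-6-methoxyphenyl)-8-methoxy-2-(2-phenylethyl)chromen-4-one | CC(=O)c1c(O)ccc(OC)c1-c1ccc(OC)c2oc(CCc3ccccc3)cc(=O)c12 | intermediate
16 | 3-phenylpropanoyl chloride | O=C(Cl)CCc1ccccc1 | starting material
17 | 2-acetyl-4-methoxy-3-[8-methoxy-4-oxo-2-(2-phenylethyl)chromen-5-yl]phenyl 3-phenylpropanoate | CC(=O)c1c(OC(=O)CCc2ccccc2)ccc(OC)c1-c1ccc(OC)c2oc(CCc3ccccc3)cc(=O)c12 | intermediate
18 | 1-{2-hydroxy-5-methoxy-6-[8-methoxy-4-oxo-2-(2-phenylethyl)chromen-5-yl]phenyl}-5-phenylpentane-1,3-dione | O=C(CC(=O)CCc1ccccc1)c1c(O)ccc(OC)c1-c1ccc(OC)c2oc(CCc3ccccc3)cc(=O)c12 | intermediate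
19 | 6,8'-dimethoxy-2,2'-bis(2-phenylethyl)-[5,5'-bichromene]-4,4'-dione | COc1ccc2oc(CCc3ccccc3)cc(=O)c2c1-c1ccc(OC)c2oc(CCc3ccccc3)cc(=O)c12 | intermediate
20 | 6,8'-dihydroxy-2,2'-bis(2-phenylethyl)-[5,5'-bichromene]-4,4'-dione (CNP0392394.0) | O=c1cc(CCc2ccccc2)oc2ccc(O)c(-c3ccc(O)c4oc(CCc5ccccc5)cc(=O)c34)c12 | target

**Totals**
Total step count: 12.
Longest linear sequence: 9 steps (7 to 20, steps 4 to 12).

**Steps most likely to fail**

**Step 8.**
- What may go wrong: protonation of the nickel allenolate before it reaches the ester (net hydroarylation without ring closure); protodeboronation of 13 at 80 °C; slow insertion of the chelated, peri-substituted arylnickel; or phosphine-induced isomerisation of the γ-alkoxy ynone.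
- Fallback: known chemistry that makes the inter-ring bond by cross-coupling of two finished chromones. It sets out from 13 and 8 and comes back at 19.
- 2'-Hydroxy-5'-methoxyacetophenone F1 (purchased) would be condensed with 8 (NaH, THF, reflux) to 1-(2-hydroxy-5-methoxyphenyl)-5-phenylpentane-1,3-dione F2. This would be cyclodehydrated (conc. HCl, MeOH, reflux) to 6-methoxy-2-(2-phenylethyl)chromen-4-one F3. Bromination at the peri position under the conditions of step 5 would then give 5-bromo-6-methoxy-2-(2-phenylethyl)chromen-4-one F4.
- Suzuki–Miyaura coupling of F4 with 13 (Pd(OAc)2, SPhos, K3PO4, toluene/H2O, 100 °C) should give 19. Steps 1 to 3 and 8 to 11 then fall away.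

**Step 9.**
- What may go wrong: acid-induced hydrolysis of the enol-ether tautomer of the substrate, with loss of the methyl ether and over-oxidation towards a quinone; slow palladium enolate formation next to the crowded ene-dione; or competing dehydrogenation of the phenethyl chain.
- Fallback: sets out from 14 and comes back at 15.
- Catalytic DBU in toluene should shift 14 to its hydrogen-bonded dienol tautomer 5-(6-acetyl-5-hydroxy-2-methoxycyclohexa-1,5-dien-1-yl)-8-methoxy-2-(2-phenylethyl)chromen-4-one F5.
- F5 is a cyclohexa-1,3-diene, which DDQ (1.05 equiv, toluene, rt) should aromatise by hydride abstraction. The ring is then treated as a dihydroarene under acid-free and metal-free conditions, not as a ketone to be dehydrogenated through its enolate.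

**Step 3.**
- What may go wrong: consumption of acetyl chloride through ketene formation with the amine; amine-induced isomerisation of the γ-alkoxy ynone to an allenyl ketone; or conjugate addition of amine or chloride to the product.
- Fallback: sets out from 4 and comes back at 6.
- Heating 4 with Bu3SnOMe (neat, 70 °C, methanol removed under reduced pressure) should give methyl 4-methoxy-6-(tributylstannyl)hex-5-ynoate F6.
- Base-free Stille acylation of F6 with 5 (PdCl2(PPh3)2, ClCH2CH2Cl, 60 °C) should deliver 6 in the absence of any amine.

**Further compounds**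
F1 | step 8 | 2'-hydroxy-5'-methoxyacetophenone | CC(=O)c1cc(OC)ccc1O
F2 | step 8 | 1-(2-hydroxy-5-methoxyphenyl)-5-phenylpentane-1,3-dione | COc1ccc(O)c(c1)C(=O)CC(=O)CCc1ccccc1
F3 | step 8 | 6-methoxy-2-(2-phenylethyl)chromen-4-one | COc1ccc2oc(CCc3ccccc3)cc(=O)c2c1
F4 | step 8 | 5-bromo-6-methoxy-2-(2-phenylethyl)chromen-4-one | COc1ccc2oc(CCc3ccccc3)cc(=O)c2c1Br
F5 | step 9 | 5-(6-acetyl-5-hydroxy-2-methoxycyclohexa-1,5-dien-1-yl)-8-methoxy-2-(2-phenylethyl)chromen-4-one | CC(=O)C1=C(O)CCC(OC)=C1c1ccc(OC)c2oc(CCc3ccccc3)cc(=O)c12
F6 | step 3 | methyl 4-methoxy-6-(tributylstannyl)hex-5-ynoate | CCCC[Sn](CCCC)(CCCC)C#CC(OC)CCC(=O)OC
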